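Count the J left, not the Z made, and hold it against two amounts: the charge of E and the charge of J.

| setting | Thursday's | Sunday's | south-east | south-west | west |
|---|---|---|---|---|---|
| J | 0.11 M (fed, over 5.0 min) | 0.11 M (fed, over 5.0 min) | 0.11 M (fed, over 5.0 min) | 0.11 M (fed, over 5.0 min) | 0.11 M (fed, over 5.0 min) |
| E | 0.093 M | 0.16 M | 0.140 M | 0.110 M | 0.190 M |
| remark | run made earlier | run made earlier |  |  |  |
| time |  |  | 30 h | 30 h | 30 h |

| run | time / h | J / % | Z / % |
|---|---|---|---|
| Thursday's | 8.00 | 45.9 | 53.7 |
| Thursday's | 15.0 | 46.4 | 53.8 |
| Thursday's | 25.0 | 45.7 | 54.2 |
| Thursday's | 30.0 | 46.0 | 54.0 |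
| Sunday's | 2.50 | 34.1 | 65.9 |
| Sunday's | 6.00 | 29.0 | 71.0 |
| Sunday's | 12.0 | 28.1 | 72.5 |
| Sunday's | 30.0 | 28.2 | 71.7 |

(each reading ± 0.3 percentage points)

- part of the J that has reacted at the end, south-east
- part of the J that has reacted at the end, south-west
- part of the J that has reacted at the end, west
- what raising the concentration of E from its lowest to its highest value here does to the part of the J that has reacted (changes below 5 percentage points count as none) (it falls / it rises / no change)



Thursday's run is flat from 8.00 h and Sunday's from 12.0 h, with J at 46.0 % and 28.2 %. My own reading is a choice, not a finding: I take the plateau to mark the end of the reaction of E with J, and I take part of E to go somewhere other than to Z. I also take J to fall in proportion to itself, so the logarithm of the inverse of its fraction left counts the E it has met. That count should follow the ratio of E charged to J charged. At a small ratio, the count divided by that ratio is the share of E that reaches J. Thursday's last reading gives 0.918 and Sunday's 0.870. Their mean, 0.894, is my reading of the E share: the natural logarithm of the inverse of the J fraction left, divided by the ratio of E charged to J charged. Sunday's reading is lower than Thursday's, so my figure for west, whose E is higher than Sunday's, may come out high.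

My reckoning gives 68.0 % reacted in south-east, 59.1 % in south-west and 78.7 % in west.

The forecast, on the grounds “I read this as J + E ⇌ Z”, gives 68 %, 60 % and 76.5 %, and says it rises. The two part at west, where my figure is higher than the forecast's.

The flasks give 67.8 %, 59.6 % and 77.5 %: it rises, by 18 percentage points. Each stands inside the forecast's range .

    J + E → Q + Z (k = 0.00510 L mol⁻¹ s⁻¹)
    E + Q ⇌ D, settled at all times (K = 160 L mol⁻¹)
    2 E → L (k = 0.00330 L mol⁻¹ s⁻¹)
    Q → G (k = 0.00370 s⁻¹)

South-east has moved by 5 points once its E stands at 0.121 M or 0.163 M, or its J at 0.0940 M or 0.128 M, and that is outside the forecast's range for that flask. West ends with 0 % of its E still there unbound, which makes E the limiting reagent, and with 23 % of its J. A neighbour of west takes 0.44 M of J, so its ratio of E to J is 0.432. The E share then leaves 68.0 % of the J in that neighbour. That neighbour ends with 68 % of its J.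

The readings stem from a simulated flask with made-up constants; scatter was added.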